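A flask set to run for 3.0 d is slow, and the first thing to find is how many chains will share its monomer, since the average length is monomer in chains divided by chains begun.

free monomer 0.81 M; initiator 16 mM; impurity 21 mM; time 3.0 d

- whether the average number of monomer units in a chain (chains begun, living or dead) reaches 90 by 3.0 d (yes / no)
- average number of monomer units in a chain (chains begun, living or dead) at 3.0 d

- two of one species on the left: rate k times its square, two consumed each time
- the average divides the monomer in chains by the number of chains begun, living and dead together
- run time (flask): 3.0 d

    free monomer + initiator → living end + monomer in chains (k1 = 2.47 × 10⁻⁴ /M/s)
    free monomer + living end → monomer in chains + living end, rate k2*[living end]*[free monomer] (k2 = 0.00174 /M/s)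
    2 initiator → spent initiator A (k3 = 0.00435 /M/s)
    initiator + monomer in chains → spent initiator B (k4 = 5.73 × 10⁻⁵ /M/s)
    initiator + impurity → spent initiator C (k5 = 0.289 /M/s)

Our reckoning sets side by side the first-order losses of initiator at the charge:

- to impurity: 0.00607 /s
- to free monomer, which begins a chain: 2.00 × 10⁻⁴ /s
- to itself, counting the two consumed per turn: 1.39 × 10⁻⁴ /s

The first row stands 30.3 times above the second, so at the charge the impurity takes initiator faster than free monomer does, and the impurity's charge exceeds the initiator's. The third row lies below the second and falls as initiator falls, so we drop it.

Dividing the second row by the first, with free monomer held at its charge, gives the chains begun, L, as 0.692 mM times the logarithm of impurity charged over impurity left. Taking the impurity left as its charge less the initiator's gives 0.993 mM, and adding those chains back to the impurity left gives L = 0.868 mM.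

No listed step removes a living end, so free monomer then falls pseudo-first-order at 0.130 /d, with a half-life of 5.31 d, far beyond the initiator's lifetime of 2.75 min in the first row, which justifies holding free monomer at its charge. Our answers are 302 units and yes.

The forecast answers yes and 302, holding that “the initiator is gone within hours”.

The simulation gives yes and 303.

In this flask, half of the turnover of the step from initiator and impurity to spent initiator C is done by 0.0373 h, against 1.36 d for the growth step. The living end stands at 8.56 × 10⁻⁴ M at 0.300 d and at 8.56 × 10⁻⁴ M at 3.00 d. Carrying our 0.868 mM into the same flask left for twice the time, the same first-order fall puts the length at 507, and that run stands at 509.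

The constants used here are those of an exercise.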